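# Proposed synthesis of CNP0171674.1 (19) from myo-inositol by methylene transfer to a protected inosose

## The problem

1. Compound 19 is a cyclohexane whose six ring carbons all carry oxygen. C1 is the quaternary oxirane carbon bearing the exocyclic C7 (as CH2OBz), C2 and C3 are the acetoxy carbons, C4 and C5 the carbinol carbons and C6 the oxirane CH; On is the oxygen on Cn, β the face of C7 and α the other face. On this numbering the substituents are O1 α (shared with C6), O2 α, O3 β, O4 α and O5 β.
2. Six contiguous stereocentres must be set, one of them quaternary and part of a trisubstituted oxirane cis-fused to the ring.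
3. The seven oxygens play four roles (oxirane, two acetates, two free hydroxyls, one side-chain benzoate), so O2/O3, O4/O5 and O7 must stay distinguishable throughout.
4. The oxirane does not tolerate strong acid or free nucleophiles, and the esters migrate to neighbouring hydroxyls under base (O3 to O4, and O2 or O7 to O1 whenever the tertiary hydroxyl is free). The closing steps must therefore be brief, mild or intramolecularly driven.
5. O2 to O5 are all trans and hence all equatorial on one chair, which fixes the conformation and lets the existing centres decide what happens at C1 and C6.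
6. The enabling feature is that the oxirane oxygen is trans to O5. If the C6–O1 bond is made last, by O1 displacing an oxygen leaving group on C6 with inversion, C6 first carries a β (axial) oxygen, and C2 to C6 then show exactly the pattern of myo-inositol with its single axial hydroxyl at C6.
7. C1 is then the carbon of a ketone next to that axial oxygen, C7 is the only carbon to add and C1 the only stereocentre to create. An axial O1 is automatically anti-periplanar to the C6–O bond it must later break.

## Retrosynthesis

**19 from 18.** The last bond cut is the benzyl C–O bond on O4. Hydrogenolysis is the one deprotection neutral enough for a product holding an oxirane, a free trans-diol and three esters. A silyl ether would need fluoride or acid, and an ester could not be told from the acetates. Compound 18 differs from 19 only by this ether, and the forward step must leave the non-benzylic oxirane alone.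

**18 from 16.** The oxirane C6–O1 bond is cut. Closure from O1 onto C6 with inversion needs a tertiary O1–H (α, axial) and a β (axial) leaving group on C6. In cyclic sulfate 16 both O5 and O6 are activated, so the hindered axial O6–H need not be sulfonylated selectively beside the equatorial O5–H. Only C6 has an anti-periplanar internal nucleophile, and O5 leaves as the sulfate monoester 17, hydrolysed in the same flask. The forward reaction must outpace acyl transfer to the alkoxide.

**16 from 14 from 13.** The cyclic sulfate comes from the cis-5,6-diol 14 through sulfite 15, and the diol from the cis-fused isopropylidene ketal of 13. The O1/O6 pair is trans-diaxial and cannot form a five-membered ring, so the tertiary hydroxyl stays out of both operations.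

**13 from 11 and 12.** The C7–O bond to the benzoate is cut: benzoic acid 12 opens spiro-oxirane 11 at its CH2 group. This puts the benzoate on O7 with no choice between hydroxyls and uncovers the tertiary O1–H in the same event. Selective benzoylation of a 1,7-diol would be a step longer. The opening is placed after the acetates so that no intermediate combines a free O1–H with the trans-ketal, which could migrate to the cis O1/O2 pair under acid.

**11 from 10 from 9.** The two acetyl C–O bonds are cut back to diol 10, and this to the trans-fused isopropylidene ketal of 9. A trans-fused dioxolane on a cyclohexane is strained and is removed under conditions that leave the cis-fused one in place. One type of protecting group thus serves two differently timed purposes, and O2/O3 are separated from O5/O6 without extra ether groups.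

**9 from 6 and 7 (key disconnection).** The C1–C7 and C7–O1 bonds are cut, giving ketone 6 and a CH2 unit from trimethylsulfoxonium iodide 7, by way of betaine 8. Against methylenation followed by epoxidation this is one step instead of two, creates C1 under thermodynamic control, and delivers O1 axial. A sulfonium ylide would add axially and give the C1 epimer. Ketone 6 has five stereocentres, all from the cyclitol, on a chair locked by two fused ketals.

**6 from 5 from 4 from 3 from 2 from 1.** Ketone 6 comes from alcohol 5 by oxidation. One diketalisation sorts the six hydroxyls of myo-inositol 1: in 2 the cis pair O5/O6 and the trans pair O2/O3 are bridged, leaving O1–H and O4–H. These differ in reactivity, O1–H (next to the axial oxygen) acylating first. A camphanate on O1 (3) therefore both resolves the racemate and covers O1 while O4 is benzylated (4); its removal gives 5. A chiral ketal in place of the resolution would fix the enantiomer earlier, but leaves four free hydroxyls to sort and costs more steps than it saves.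

## Roads not taken

**Alternative 1:** The cut removes the C1–O and C4–O bonds together. Endoperoxide A1 would come from diene A2, a trans-5,6-dioxygenated cyclohexa-1,3-diene already carrying the benzoyloxymethyl group. Dye-sensitised singlet oxygen would add across C1 and C4 on the α face, syn to the free O2–H and anti to the silyl ether on O3.
- Merits: one step installs O1 on the quaternary carbon and O4 with the correct cis relation, and C7 with its benzoate is present from the start. In step count this road would probably beat the chosen one.
- Weak points: A1 has O1 on the wrong partner for the oxirane, and the C5=C6 alkene must still become C5–OH (β) and C6–O1. One way is a peroxide-to-bis-oxirane rearrangement and then a regioselective hydrolytic opening at C5 beside the C1/C6 oxirane. The other is O–O reduction, β-face epoxidation against the directing effect of two allylic hydroxyls, and a Payne transposition of uncertain equilibrium position. A1 has a hydrogen on a peroxide carbon (C4) and can fragment under base (Kornblum–DeLaMare), ene reaction competes with cycloaddition, and enantiopure A2 is not a pool compound.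
- Comparison: against the shorter count, the chosen plan takes five stereocentres from a cyclitol, makes the sixth in a locked chair, and settles the sorting of the oxygens before any sensitive function appears.

**Alternative 2:** The cut is the C2–O bond. The achiral para-quinol A4 forms an arylboronate hemiester at its tertiary hydroxyl (phenyl in A3). Under a chiral amine–thiourea catalyst the B–OH adds to one of the two enantiotopic enone arms, giving the cis-fused boronate A3 with C1 and C2 set and O1/O2 cis.
- Merits: catalytic enantioselection instead of a resolution (the chosen route discards half of 2 in step 2), a short entry from a phenol, C7 and benzoate in place, few protecting groups.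
- Weak points: only two of six stereocentres are made. A3 still needs O3 introduced next to the ketone and trans to O2, the C4 carbonyl reduced to the α alcohol, and the C5=C6 enone turned into C5–OH and the C6–O1 bond. Each of these is under substrate control on a ring with no conformational anchor, and the benzoate must survive enolate and hydride chemistry. The enantioselectivity with an acyloxymethyl group on the quaternary carbon is not assured.
- Comparison: the chosen plan is longer before its key step but has nothing stereochemical left to prove after it.

**Alternative 3:** The cut is the C1=C6 bond. The pentose-derived acyclic diene A6, with a vinyl terminus at C6 and a 2-(benzyloxymethyl)vinyl unit at C1, would close with the second-generation Grubbs catalyst, RuCl2(=CHPh)(PCy3)(H2IMes), to the protected 1-(benzyloxymethyl)conduritol B A5.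
- Merits: a dependable ring closure (six-membered ring, trisubstituted alkene), absolute configuration from a sugar without resolution, and a protecting-group pattern that already separates O2/O3 (PMB) from O4/O5 (benzyl). After PMB removal the free allylic O2–H could direct epoxidation of C1=C6 to the α face and give the oxirane directly. In that respect this road is more direct than the cyclic sulfate sequence of the chosen route.
- Weak points: the sugar supplies three stereocentres only, and the fourth carbinol centre comes from adding a branched vinyl nucleophile to an α-alkoxy aldehyde with uncertain diastereoselectivity. Chain extension at both ends costs steps. O7 is a third benzyl ether, so after hydrogenolysis the benzoate must be placed selectively on the primary hydroxyl of a triol that also holds two migratable acetates and an oxirane.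
- Comparison: the chosen plan delivers the benzoate to C7 by oxirane opening, where it cannot be misplaced, and has all ring oxygens present from the first step.

Key step: step 6

## Route

Assumption: which of the two camphanates of step 2 crystallises first is not predicted; the ester kept is the one whose cyclitol part has the configuration drawn for 3, to be confirmed by X-ray analysis with the camphanoyl group as internal reference.

Step 1
Reactants: 1 myo-inositol
Product: 2 (±)-1,2:4,5-di-O-isopropylidene-myo-inositol (O5/O6 cis-ketal, O2/O3 trans-ketal, O1–H and O4–H free)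
Conditions: Me2C(OMe)2, TsOH·H2O (cat.), DMF, 100 °C; Et3N; crystallisation
Reagents that add atoms: 2,2-dimethoxypropane, COC(C)(C)OC
Why: Acid-catalysed transketalisation under thermodynamic control bridges the cis pair (axial O6 with O5) and one trans-diequatorial pair; of the three diketals formed, the 1,2:4,5-isomer is the one that crystallises. It is racemic because the two ways of placing the cis-ketal on the meso cyclitol are mirror images.

Step 2
Reactants: 2 (±)-1,2:4,5-di-O-isopropylidene-myo-inositol
Product: 3 1D-1-O-[(1S)-camphanoyl]-2,3:5,6-di-O-isopropylidene-myo-inositol (single diastereomer, O4–H free)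
Conditions: (1S)-(−)-camphanic chloride (1.0 equiv), Et3N, DMAP (cat.), CH2Cl2, −20 → 0 °C; fractional crystallisation of the diastereomers
Reagents that add atoms: (1S)-(−)-camphanic chloride, O=C(Cl)[C@@]12CC[C@@](C)(C(=O)O1)C2(C)C
Why: Regioselective acylation of O1–H, the hydroxyl beside the axial ketal oxygen and the more reactive of the two in diketals of this type, combined with classical resolution through diastereomeric esters. The absolute configuration of C2–C6 is fixed here by selecting the diastereomer; no bond at a stereocentre is made or broken.

Step 3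
Reactants: 3 1D-1-O-[(1S)-camphanoyl]-2,3:5,6-di-O-isopropylidene-myo-inositol
Product: 4 1D-4-O-benzyl-1-O-[(1S)-camphanoyl]-2,3:5,6-di-O-isopropylidene-myo-inositol
Conditions: 2-benzyloxy-1-methylpyridinium triflate, MgO, PhCF3, 85 °C
Reagents that add atoms: 2-benzyloxy-1-methylpyridinium triflate, C[n+]1ccccc1OCc1ccccc1.[O-]S(=O)(=O)C(F)(F)F
Why: Thermal benzyl transfer from the pyridinium salt under neutral conditions; with no base the ester stays in place, and MgO takes up the acid so both ketals survive. O4 lies para to O1 across the ring, so the ester cannot migrate to it.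

Step 4
Reactants: 4 1D-4-O-benzyl-1-O-[(1S)-camphanoyl]-2,3:5,6-di-O-isopropylidene-myo-inositol
Product: 5 1D-4-O-benzyl-2,3:5,6-di-O-isopropylidene-myo-inositol
Conditions: K2CO3 (cat.), MeOH, rt
Reagents that add atoms: none
Why: Base-catalysed methanolysis (transesterification) of the ester; the ketals and the benzyl ether are inert to methoxide.

Step 5
Reactants: 5 1D-4-O-benzyl-2,3:5,6-di-O-isopropylidene-myo-inositol
Product: 6 1D-4-O-benzyl-2,3:5,6-di-O-isopropylidene-myo-inos-1-ose (C1 ketone)
Conditions: Dess–Martin periodinane, pyridine, CH2Cl2, 0 °C → rt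
Reagents that add atoms: none
Why: Dess–Martin oxidation of the only free hydroxyl; the buffered, non-basic medium keeps the two α-stereocentres (C2, C6) and the acid-labile trans-ketal intact. The ketone is used without aqueous exposure to avoid hydrate formation.

Step 6
Reactants: 6 1D-4-O-benzyl-2,3:5,6-di-O-isopropylidene-myo-inos-1-ose; 7 trimethylsulfoxonium iodide
Product: 9 spiro-oxirane at C1 (O1 α axial; C7H2 β equatorial; both ketals and the benzyl ether kept), via sulfoxonium betaine 8 (not isolated)
Conditions: 7, NaH, DMSO, rt (ylide formation); then 6 in THF, 0 °C → rt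
Reagents that add atoms: trimethylsulfoxonium iodide (compound 7), C[S+](C)(C)=O.[I-]
Why: Corey–Chaykovsky methylene transfer, the known way to turn cyclohexanones and protected inososes into spiro-oxiranes. The ylide carbon adds to the C1 carbonyl and forms the C1–C7 bond of betaine 8; with the stabilised sulfoxonium ylide this addition is reversible, and the slow step is the 3-exo-tet displacement of dimethyl sulfoxide by the alkoxide, which forms the C7–O1 bond and closes the oxirane. The ring is held in one chair by the cis-fused ketal at C5/C6 (O6 axial) and the trans-fused ketal at C2/C3, so the two possible betaines differ only in whether the bulky CH2S(O)Me2 group sits equatorial or axial. The equatorial one is favoured, and its axial alkoxide lies anti to the C6–O dipole; closure from it gives C1 with O1 α (axial) and C7 β (equatorial). This is the one new stereocentre, and it is controlled by the locked chair of the substrate, not by a reagent. The step needs facial selectivity at C1 and must be faster than enolisation. The oxygens β to the carbonyl are ring ethers held equatorial and so are poor leaving groups for elimination, the C6 hydrogen is equatorial and badly aligned for removal, and the axial C2 hydrogen is protected only by using a slight excess of ylide at low temperature.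

Step 7
Reactants: 9 spiro-oxirane
Product: 10 2α,3β-diol (trans-ketal removed; cis-5,6-ketal, benzyl ether and spiro-oxirane kept)
Conditions: HOCH2CH2OH, TsOH·H2O (cat.), CH2Cl2, 0 °C → rt; Et3N quench
Reagents that add atoms: none
Why: Selective acid-catalysed transketalisation: the strained trans-fused dioxolane exchanges much faster than the cis-fused one. Compound 9 has no free hydroxyl that could capture the ketal, and the oxirane is deactivated towards ionisation by the C–O bonds on both neighbouring carbons.

Step 8
Reactants: 10 2α,3β-diol
Product: 11 2α,3β-diacetate of the spiro-oxirane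
Conditions: Ac2O, pyridine, DMAP (cat.), CH2Cl2, 0 °C → rt
Reagents that add atoms: acetic anhydride, CC(=O)OC(C)=O
Why: Standard acylation of two secondary hydroxyls; pyridine is too weak a base to start a Payne rearrangement of the neighbouring oxirane.

Step 9
Reactants: 11 2α,3β-diacetate of the spiro-oxirane; 12 benzoic acid
Product: 13 tertiary alcohol (1α-OH, 1β-CH2OBz, 2α,3β-diacetate, 4α-OBn, 5β,6β-O-isopropylidene)
Conditions: PhCO2H (3 equiv), PhCO2Na (0.5 equiv), DMF, 100 °C
Reagents that add atoms: benzoic acid (compound 12), O=C(O)c1ccccc1
Why: SN2 opening of the 2,2-disubstituted oxirane by benzoate at its CH2 carbon, the only carbon open to attack; the C1–O bond is untouched, so C1 keeps its configuration. Excess benzoic acid protonates the tertiary alkoxide as it forms, before it can take the acetyl group from the cis O2.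

Step 10
Reactants: 13 tertiary alcohol
Product: 14 1α,5β,6β-triol (2α,3β-diacetate, 4α-OBn, 7-OBz)
Conditions: CF3CO2H/H2O (9:1), 0 °C
Reagents that add atoms: none
Why: Acid hydrolysis of the remaining cis-fused ketal; esters and the benzyl ether are stable, and the trans-diaxial O1/O6 pair cannot re-form a ketal.

Step 11
Reactants: 14 1α,5β,6β-triol
Product: 16 5β,6β-cyclic sulfate, via cyclic sulfite 15 (not isolated)
Conditions: SOCl2 (1.2 equiv), Et3N, CH2Cl2, 0 °C; then RuCl3·xH2O (cat.), NaIO4, MeCN/CCl4/H2O, 0 °C, short reaction time
Reagents that add atoms: thionyl chloride, O=S(Cl)Cl; sodium periodate, [Na+].[O-]I(=O)(=O)=O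
Why: Cyclic sulfite formation on the cis-diol followed by ruthenium-catalysed periodate oxidation to the sulfate, the standard two-stage activation of 1,2-diols. The hindered tertiary O1–H cannot bridge to O6 and stays free; the oxidation is kept cold and brief to spare the benzyl ether.

Step 12
Reactants: 16 5β,6β-cyclic sulfate
Product: 18 4-O-benzyl ether of the target (1α,6α-oxirane and 5β-OH), via sodium sulfate monoester 17 (not isolated)
Conditions: NaH (1.1 equiv), THF, 0 °C → rt; then H2O (2 equiv), H2SO4 (cat.), 0 °C → rt
Reagents that add atoms: none
Why: The sodium alkoxide of O1, axial and anti-periplanar to the C6–O bond of the cyclic sulfate, displaces it in a 3-exo-tet SN2 reaction with inversion at C6. This sets the C6 configuration of the target; O1 cannot reach C5, which is left as a sulfate monoester. Catalytic acid with a little water then cleaves the S–O bond of the monoester (C5 retained), while the oxirane is deactivated towards ionisation by three neighbouring C–O bonds.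

Step 13
Reactants: 18 4-O-benzyl ether of the target
Product: 19 [(1S,2R,3S,4R,5R,6S)-2,3-diacetoxy-4,5-dihydroxy-7-oxabicyclo[4.1.0]heptan-1-yl]methyl benzoate (CNP0171674.1)
Conditions: H2 (1 atm), Pd(OH)2/C, EtOAc, rt
Reagents that add atoms: none
Why: Catalytic hydrogenolysis cleaves only the benzylic C–O bond; the oxirane carbons are neither benzylic nor allylic and the esters are inert. The neutral medium gives no opening for acetyl migration from O3 to the freed O4–H.

## Compound list

1 | myo-inositol | O[C@H]1[C@@H](O)[C@@H](O)[C@H](O)[C@@H](O)[C@@H]1O | starting material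
2 | (±)-1,2:4,5-di-O-isopropylidene-myo-inositol (racemate; the enantiomer shown, the one carried on, is 1D-2,3:5,6-di-O-isopropylidene-myo-inositol) | CC1(C)O[C@H]2[C@H](O)[C@H]3OC(C)(C)O[C@H]3[C@@H](O)[C@@H]2O1 | intermediate
3 | 1D-1-O-[(1S)-camphanoyl]-2,3:5,6-di-O-isopropylidene-myo-inositol | CC1(C)O[C@H]2[C@H](O)[C@H]3OC(C)(C)O[C@H]3[C@@H](OC(=O)[C@@]45CC[C@@](C)(C(=O)O4)C5(C)C)[C@@H]2O1 | intermediate
4 | 1D-4-O-benzyl-1-O-[(1S)-camphanoyl]-2,3:5,6-di-O-isopropylidene-myo-inositol | CC1(C)O[C@H]2[C@H](OCc3ccccc3)[C@H]3OC(C)(C)O[C@H]3[C@@H](OC(=O)[C@@]45CC[C@@](C)(C(=O)O4)C5(C)C)[C@@H]2O1 | intermediate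
5 | 1D-4-O-benzyl-2,3:5,6-di-O-isopropylidene-myo-inositol | CC1(C)O[C@H]2[C@H](OCc3ccccc3)[C@H]3OC(C)(C)O[C@H]3[C@@H](O)[C@@H]2O1 | intermediate
6 | 1D-4-O-benzyl-2,3:5,6-di-O-isopropylidene-myo-inos-1-ose (ketone at C1; key-step precursor) | CC1(C)O[C@H]2[C@H](OCc3ccccc3)[C@H]3OC(C)(C)O[C@H]3C(=O)[C@@H]2O1 | intermediate
7 | trimethylsulfoxonium iodide | C[S+](C)(C)=O.[I-] | starting material
8 | sulfoxonium betaine of 6 (C1 alkoxide α, axial; C7H2–S(O)Me2 β, equatorial) | CC1(C)O[C@H]2[C@H](OCc3ccccc3)[C@H]3OC(C)(C)O[C@H]3[C@@]([O-])(C[S+](C)(C)=O)[C@@H]2O1 | intermediate (not isolated)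
9 | spiro-oxirane (key-step product): C1 spiro to an oxirane with O1 α (axial) and C7H2 β (equatorial); O2 α/O3 β trans-isopropylidene; O4 α benzyl ether; O5 β/O6 β cis-isopropylidene | CC1(C)O[C@H]2[C@H](OCc3ccccc3)[C@H]3OC(C)(C)O[C@H]3[C@@]4(CO4)[C@@H]2O1 | intermediate
10 | 2α,3β-diol of the spiro-oxirane (cis-5,6-ketal and 4-O-benzyl kept) | O[C@H]1[C@H](OCc2ccccc2)[C@H]3OC(C)(C)O[C@H]3[C@@]4(CO4)[C@@H]1O | intermediate
11 | 2α,3β-diacetate of the spiro-oxirane | CC(=O)O[C@H]1[C@H](OCc2ccccc2)[C@H]3OC(C)(C)O[C@H]3[C@@]4(CO4)[C@@H]1OC(C)=O | intermediate
12 | benzoic acid | O=C(O)c1ccccc1 | starting material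
13 | tertiary alcohol: 1α-hydroxy-1β-(benzoyloxymethyl), 2α,3β-diacetoxy, 4α-benzyloxy, 5β,6β-O-isopropylidene cyclohexane | CC(=O)O[C@H]1[C@H](OCc2ccccc2)[C@H]3OC(C)(C)O[C@H]3[C@@](O)(COC(=O)c4ccccc4)[C@@H]1OC(C)=O | intermediate
14 | 1α,5β,6β-triol: 1β-(benzoyloxymethyl), 2α,3β-diacetoxy, 4α-benzyloxy | CC(=O)O[C@H]1[C@H](OCc2ccccc2)[C@@H](O)[C@@H](O)[C@@](O)(COC(=O)c3ccccc3)[C@@H]1OC(C)=O | intermediate
15 | 5β,6β-cyclic sulfite of 14 (mixture at sulfur) | CC(=O)O[C@H]1[C@H](OCc2ccccc2)[C@H]3OS(=O)O[C@H]3[C@@](O)(COC(=O)c4ccccc4)[C@@H]1OC(C)=O | intermediate (not isolated)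
16 | 5β,6β-cyclic sulfate of 14 | CC(=O)O[C@H]1[C@H](OCc2ccccc2)[C@H]3OS(=O)(=O)O[C@H]3[C@@](O)(COC(=O)c4ccccc4)[C@@H]1OC(C)=O | intermediate
17 | sodium 5β-sulfate of 18 (1α,6α-oxirane closed) | CC(=O)O[C@H]1[C@H](OCc2ccccc2)[C@@H](OS(=O)(=O)[O-])[C@@H]3O[C@]3(COC(=O)c4ccccc4)[C@@H]1OC(C)=O.[Na+] | intermediate (not isolated)
18 | 4-O-benzyl ether of the target: 1α,6α-oxirane, 1β-(benzoyloxymethyl), 2α,3β-diacetoxy, 4α-benzyloxy, 5β-hydroxy | CC(=O)O[C@H]1[C@H](OCc2ccccc2)[C@@H](O)[C@@H]3O[C@]3(COC(=O)c4ccccc4)[C@@H]1OC(C)=O | intermediate
19 | [(1S,2R,3S,4R,5R,6S)-2,3-diacetoxy-4,5-dihydroxy-7-oxabicyclo[4.1.0]heptan-1-yl]methyl benzoate (CNP0171674.1) | CC(=O)O[C@H]1[C@H](O)[C@@H](O)[C@@H]2O[C@]2(COC(=O)c2ccccc2)[C@@H]1OC(C)=O | target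

## Step count and risk

Total step count: 13. Longest linear sequence: 13 steps, from myo-inositol 1 to 19.

**Step 6 (key step).** Two processes can spoil it. The first is poor facial selectivity, if the kinetically formed betaine with C7 axial closes before the betaines equilibrate. The second is enolisation towards C2, whose hydrogen is axial; epimerisation there would turn the strained trans-fused ketal into a cis-fused one, and elimination of a β-oxygen could follow. Fallback, from 6: non-basic methylenation with Cp2TiMe2 (toluene, 65 °C) gives the 1-deoxy-1-methylidene compound F1. Epoxidation with mCPBA (NaHCO3, CH2Cl2) should then come from the α face, the axial direction normally preferred by peracids on methylenecyclohexanes and here also anti to the axial C6–O bond and remote from the cis-ketal. This changes the control element from betaine equilibration to kinetic face selection on an alkene, and the sequence rejoins the route at 9.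

**Step 12.** The tertiary alkoxide can take the acetyl group from the cis O2 or the benzoyl group from O7 instead of closing the ring. The transfers are reversible and only the C1 alkoxide can cyclise, but repeated transfers would scramble the esters. The acid used for the sulfate monoester can also open the new oxirane. In addition, the ruthenium oxidant of step 11 may attack the benzyl ether. Fallback, from 14: TBSCl and imidazole in DMF silylate the accessible equatorial O5–H to give the 5-O-TBS ether F2. Tf2O and pyridine (CH2Cl2, −30 → 0 °C) convert the axial O6–H into the triflate F3, which is displaced on warming by the anti-periplanar O1–H with pyridine as the only base, giving the silylated oxirane F4. HF·pyridine in THF removes the silyl group and returns the route to 18. This avoids the ruthenium oxidation, the strong base and the acid hydrolysis.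

**Step 7.** The danger is acid-promoted opening of the spiro-oxirane, by ethane-1,2-diol or with participation of the freed hydroxyls, during removal of the trans-ketal. Fallback, from 4, where no oxirane is present:
- The same ketal exchange gives the 5,6-diol F5 (1D numbering).
- 4-Methoxybenzyl trichloroacetimidate with La(OTf)3 (cat.) gives the bis-PMB ether F6.
- Methanolysis of the camphanate gives alcohol F7, and Dess–Martin oxidation the inosose F8.
- The ylide reaction of step 6 then gives spiro-oxirane F9, from which DDQ (CH2Cl2/pH 7 buffer) removes both PMB groups under neutral conditions.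

The sequence rejoins the route at 10.

**Step 2.** Acylation may not distinguish O1–H from O4–H cleanly, and the diastereomeric esters may not separate by crystallisation. Fallback, from 2: TBSCl and imidazole silylate O1–H to give the racemic 1-O-TBS ether F10. NaH and BnBr in DMF give the racemic 4-O-benzyl ether F11, and Bu4NF the racemic alcohol F12. This has a single free hydroxyl and is esterified with (1S)-camphanic chloride; the two camphanates are separated, and the one identical with 4 rejoins the route at 4. The resolution is thus moved to a stage with no regiochemical choice, and the neutral benzylation of step 3 is replaced by an ordinary base-mediated one.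

**Step 13.** Hydrogenolysis may open the oxirane on the palladium surface, or debenzylation at the hindered O4 may be slow enough for over-reduction to intervene. Fallback, from 16, where the oxirane does not yet exist: H2 over Pd/C in EtOAc removes the benzyl group to give the 4-hydroxy cyclic sulfate F13. Et3SiOTf and 2,6-lutidine (CH2Cl2, −78 °C) give the 4-O-triethylsilyl ether F14. NaH in THF closes the oxirane as in step 12 to the sulfate monoester F15 (not isolated). The acidic hydrolysis that follows removes the sulfate and the silyl ether together and gives 19 directly.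

## Further compounds

F1 | step 6 | 1D-4-O-benzyl-1-deoxy-2,3:5,6-di-O-isopropylidene-1-methylidene-myo-inositol (exocyclic C1=C7 alkene) | CC1(C)O[C@H]2[C@H](OCc3ccccc3)[C@H]3OC(C)(C)O[C@H]3C(=C)[C@@H]2O1
F2 | step 12 | 5-O-tert-butyldimethylsilyl ether of 14 | CC(=O)O[C@H]1[C@H](OCc2ccccc2)[C@@H](O[Si](C)(C)C(C)(C)C)[C@@H](O)[C@@](O)(COC(=O)c3ccccc3)[C@@H]1OC(C)=O
F3 | step 12 | 6-O-triflate of F2 | CC(=O)O[C@H]1[C@H](OCc2ccccc2)[C@@H](O[Si](C)(C)C(C)(C)C)[C@@H](OS(=O)(=O)C(F)(F)F)[C@@](O)(COC(=O)c3ccccc3)[C@@H]1OC(C)=O
F4 | step 12 | 5-O-tert-butyldimethylsilyl ether of 18 | CC(=O)O[C@H]1[C@H](OCc2ccccc2)[C@@H](O[Si](C)(C)C(C)(C)C)[C@@H]3O[C@]3(COC(=O)c4ccccc4)[C@@H]1OC(C)=O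
F5 | step 7 | 1D-4-O-benzyl-1-O-[(1S)-camphanoyl]-2,3-O-isopropylidene-myo-inositol (5,6-diol) | O[C@H]1[C@H](OCc2ccccc2)[C@H]3OC(C)(C)O[C@H]3[C@@H](OC(=O)[C@@]45CC[C@@](C)(C(=O)O4)C5(C)C)[C@@H]1O
F6 | step 7 | 1D-4-O-benzyl-1-O-[(1S)-camphanoyl]-2,3-O-isopropylidene-5,6-bis-O-(4-methoxybenzyl)-myo-inositol | COc1ccc(CO[C@H]2[C@H](OCc3ccccc3)[C@H]4OC(C)(C)O[C@H]4[C@@H](OC(=O)[C@@]56CC[C@@](C)(C(=O)O5)C6(C)C)[C@@H]2OCc2ccc(OC)cc2)cc1
F7 | step 7 | 1D-4-O-benzyl-2,3-O-isopropylidene-5,6-bis-O-(4-methoxybenzyl)-myo-inositol | COc1ccc(CO[C@H]2[C@H](OCc3ccccc3)[C@H]4OC(C)(C)O[C@H]4[C@@H](O)[C@@H]2OCc2ccc(OC)cc2)cc1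
F8 | step 7 | 1D-4-O-benzyl-2,3-O-isopropylidene-5,6-bis-O-(4-methoxybenzyl)-myo-inos-1-ose | COc1ccc(CO[C@H]2[C@H](OCc3ccccc3)[C@H]3OC(C)(C)O[C@H]3C(=O)[C@@H]2OCc2ccc(OC)cc2)cc1
F9 | step 7 | spiro-oxirane of F8 (O1 α axial, C7H2 β equatorial) | COc1ccc(CO[C@H]2[C@H](OCc3ccccc3)[C@H]3OC(C)(C)O[C@H]3[C@@]3(CO3)[C@@H]2OCc2ccc(OC)cc2)cc1
F10 | step 2 | (±)-1-O-tert-butyldimethylsilyl-2,3:5,6-di-O-isopropylidene-myo-inositol (racemate; one enantiomer shown) | CC1(C)O[C@H]2[C@H](O)[C@H]3OC(C)(C)O[C@H]3[C@@H](O[Si](C)(C)C(C)(C)C)[C@@H]2O1
F11 | step 2 | (±)-4-O-benzyl-1-O-tert-butyldimethylsilyl-2,3:5,6-di-O-isopropylidene-myo-inositol (racemate; one enantiomer shown) | CC1(C)O[C@H]2[C@H](OCc3ccccc3)[C@H]3OC(C)(C)O[C@H]3[C@@H](O[Si](C)(C)C(C)(C)C)[C@@H]2O1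
F12 | step 2 | (±)-4-O-benzyl-2,3:5,6-di-O-isopropylidene-myo-inositol (racemate of 5; one enantiomer shown) | CC1(C)O[C@H]2[C@H](OCc3ccccc3)[C@H]3OC(C)(C)O[C@H]3[C@@H](O)[C@@H]2O1
F13 | step 13 | 4-hydroxy analogue of cyclic sulfate 16 | CC(=O)O[C@H]1[C@H](O)[C@H]2OS(=O)(=O)O[C@H]2[C@@](O)(COC(=O)c2ccccc2)[C@@H]1OC(C)=O
F14 | step 13 | 4-O-triethylsilyl ether of F13 | CC(=O)O[C@H]1[C@H](O[Si](CC)(CC)CC)[C@H]2OS(=O)(=O)O[C@H]2[C@@](O)(COC(=O)c2ccccc2)[C@@H]1OC(C)=O
F15 | step 13 | sodium 5β-sulfate of the 4-O-triethylsilyl 1α,6α-oxirane (not isolated) | CC(=O)O[C@H]1[C@H](O[Si](CC)(CC)CC)[C@@H](OS(=O)(=O)[O-])[C@@H]2O[C@]2(COC(=O)c2ccccc2)[C@@H]1OC(C)=O.[Na+]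
A1 | alternative 1 | C1,C4-endoperoxide (2,3-dioxabicyclo[2.2.2]oct-5-ene) with 1-CH2OBz, 2-OH, 3-OTBS | CC(C)(C)[Si](C)(C)O[C@H]1[C@H]2C=C[C@@](OO2)(COC(=O)c3ccccc3)[C@@H]1O
A2 | alternative 1 | trans-5-silyloxy-6-hydroxy-1-(benzoyloxymethyl)cyclohexa-1,3-diene | CC(C)(C)[Si](C)(C)O[C@H]1C=CC=C(COC(=O)c2ccccc2)[C@@H]1O
A3 | alternative 2 | cis-fused phenylboronate of the 4,5-dihydroxycyclohex-2-enone (C1 and C2 set) | O=C1C[C@H]2OB(c3ccccc3)O[C@@]2(COC(=O)c3ccccc3)C=C1
A4 | alternative 2 | 4-(benzoyloxymethyl)-4-hydroxycyclohexa-2,5-dienone (para-quinol) | O=C1C=CC(O)(COC(=O)c2ccccc2)C=C1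
A5 | alternative 3 | protected 1-(benzyloxymethyl)conduritol B (2,3-di-O-PMB, 4,5-di-O-benzyl) | COc1ccc(CO[C@H]2[C@H](OCc3ccccc3)[C@@H](OCc3ccccc3)C=C(COCc3ccccc3)[C@@H]2OCc2ccc(OC)cc2)cc1
A6 | alternative 3 | acyclic 1,7-diene with vinyl and 2-(benzyloxymethyl)vinyl termini | C=C[C@H](OCc1ccccc1)[C@@H](OCc1ccccc1)[C@H](OCc1ccc(OC)cc1)[C@@H](OCc1ccc(OC)cc1)C(=C)COCc1ccccc1
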